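Compound numbers used throughout: 1 nerol, 2 its TBS ether, 3 the ω-hydroxylated ether, 4 the allylic bromide, 5 (2E,6E)-farnesol, 6 farnesyl bromide, 7 farnesyl phenyl sulfone, 8 lithiated 7, 9 the C25 sulfone, 10 the C25 silyl ether, 11 (2Z,6E,10E,14E)-geranylfarnesol, 12 its chloride, 13 its diphosphate, 14 the deoxy macrocycle, 15 the target.

## Analysis of the target

The target 15 is a monocyclic C25 diol built on a 14-membered carbocycle. Atom numbers used here: C1 is the ring carbinol carbon, C2 to C14 are the other ring carbons counted towards the Z alkene, C15 to C19 are the side-chain carbons; open-chain precursors keep these numbers. The ring holds three methyl-bearing trisubstituted alkenes in a 1,5-relationship, C3=C4 (Z), C7=C8 (E) and C11=C12 (E), and C1 carries a tertiary hydroxyl and the side chain, which ends in an (E)-2-methylallylic alcohol at C18=C19. There are only two stereocentres, the tertiary carbinol C1 (S) and the adjacent methyl-bearing methine C15 (R), and nothing else in the molecule is close enough to relay stereochemical information to them. The two ring arms at C1 differ only from the β-carbon onwards (C2 is allylic, C14 homoallylic) and C15 has no heteroatom handle, so neither centre is easy to reach by reagent control. Sensitive features are the tertiary homoallylic alcohol (ionisation, dehydration), the skipped polyene (transannular cation–alkene closure, alkene migration under acid), the Z alkene and the primary allylic alcohol. The difficulty lies in closing a 14-membered ring while fixing an isolated stereodiad and in telling four similar trisubstituted alkenes apart. The plan rests on the chain C2–C3…C14–C1–C15…C19 with methyl groups on C4, C8, C12, C15 and C19: it is an unbroken head-to-tail pentaprenyl chain, and the ring bond C1–C2, the hydrogen on C15 and the hydroxyl on C1 are the marks of a 1,14-cyclisation followed by a 1,2-hydride shift and hydration.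

## Retrosynthetic reasoning

From 15 back to 14: the C–O bond of the primary alcohol is removed first. The side-chain terminus of 14 is the only isopropylidene group in the molecule, and allylic oxidation of such termini goes to the (E)-methyl group, so the hydroxyl can be added last. This leaves the precursor of the ring-forming step as an unmodified isoprenoid chain.

From 14 back to 13: the ring bond C1–C2 is cut, the hydrogen on C15 is returned to C1 and the hydroxyl on C1 is taken away, which gives the open-chain allylic diphosphate 13. C1–C2 is the only ring bond whose cleavage leaves a regular, unbranched polyprenyl chain with every alkene already in place (the Z alkene C3=C4 included). In the forward direction one event has to ionise C2, close the 14-membered ring onto C1, move hydride from C1 to C15 and hydrate C1. That is the reaction type of ionisation-initiated terpene synthases, and it makes the ring and both stereocentres at once from an achiral chain.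

From 13 back to 11 through 12: the diphosphate is traced to the primary allylic chloride and then to the alcohol. Only the C2–O bond changes. The forward steps must be neutral and low in temperature, because the Z-allylic system at C2–C4 ionises easily.

From 11 back to 7 and 4 through 10 and 9: after removal of the silyl group, the chain is cut at C9–C10 between two allylic methylene groups. This splits it into a C10 piece that carries the Z alkene and a C15 piece that carries the E alkenes, so none of the five alkenes has to be constructed. The bond is made by alkylating an α-sulfonyl allyl carbanion (C10) with an allylic bromide (C9). The sulfonyl group is put on the C15 half, where it sits on a carbon bound to a CH= unit; reductive removal then has a clear preference for the less substituted allyl terminus and leaves the C11=C12 alkene where it is. The reverse polarity would place the sulfonyl group next to the methyl-bearing alkene carbon and make that removal ambiguous.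

From 4 back to 1 and from 7 back to 5: bromide 4 comes from nerol 1 by protection (2), allylic hydroxylation of the (E)-methyl group (3) and bromination. Sulfone 7 comes from farnesol 5 through bromide 6. Both terpenols are commercial and supply the Z and the E,E geometry.

## Alternatives that were turned down

Alternative 1: C1 and C15 are taken as the quaternary α-carbon and the methyl-bearing β-carbon of the cyclopentanone A1, whose carbonyl carbon is C18. The key step is a peracid Baeyer–Villiger oxidation that puts oxygen between C18 and C1 with retention and gives the six-membered lactone A2. In its favour, the relative configuration of the vicinal centres is set on a small ring, where alkylation trans to a neighbouring methyl group is dependable, and migration of the more substituted carbon with retention is dependable too. On this point it is stronger than the chosen plan, since it needs no catalyst that still has to be found. Against it, A2 contains neither the macrocycle nor any of the four trisubstituted alkenes. Its two alkynes must still be turned into methyl-bearing alkenes of defined geometry, the C7=C8 unit inserted, the ring closed and the lactone carbonyl worked up into the (E)-allylic alcohol, and the quaternary centre needs two alkylations at the more hindered α-position. The chosen plan offers in exchange a ring closure that delivers ring, stereodiad and all ring alkenes together, in about half the number of steps.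

Alternative 2: the ring is opened at C3≡C4, written as an alkyne. The key step is ring-closing alkyne metathesis of the methyl-capped diyne A3 with a molybdenum alkylidyne such as (4-MeOC6H4)C≡Mo(OSiPh3)3, with loss of but-2-yne, to the 14-membered cycloalkyne A4; a hydroxyl-directed methylmetalation then makes the Z alkene. In its favour, this metathesis closes 14-membered rings reliably and ignores alkenes, and the Z geometry is made by a syn addition anchored on the C1 oxygen. In that respect it is at least as secure as the chosen plan, where the Z geometry has to survive ionisation in an active site. Against it, A3 already contains the C1/C15 stereodiad, which must be built in open-chain form without nearby control elements; two E alkenes and two silyl ethers have to be carried; the silyl group on the C1 oxygen must come off before the directed step; and the methyl must be delivered to C4 and not C3. The step count is roughly double. The chosen plan imports every alkene from the terpene pool and has no stereocentre to protect before the key step.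

Alternative 3: the ring is opened at C13–C14. The key step is deprotonation of the allylic sulfone A5 with LiN(SiMe3)2 and attack of the C13 carbanion on the CH2 terminus (C14) of a 2,2-disubstituted epoxide, giving the macrocyclic hydroxy sulfone A6. In its favour, all alkenes arrive intact from terpene building blocks, the C1 configuration rides in with the epoxide and is not touched by the ring closure, and carbanion–epoxide closures of 14-membered terpenoid rings are established. It is the most robust of the three and uses only shelf reagents, and for that reason its ring closure is kept as the fallback for the key step. Against it, the epoxide next to C15 must first be made as a single stereoisomer. The sulfonyl group on C13 also sits beside the methyl-bearing alkene carbon, so its reductive removal passes through an allyl intermediate with two similar termini (C13 and C11) and risks alkene migration or loss of the 11E geometry. The route is much longer. The chosen plan creates both centres and the ring in one step and needs only a regiochemically clear desulfonylation.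

Key step: step 11

Assumption: diphosphate 13 is drawn as the free acid but is made, stored and used as its ammonium salt; sulfone 9 is formed as both epimers at the sulfonyl-bearing carbon, which does not matter because that centre is removed in step 7.

## Route

Step 1
Reactants: 1 nerol, (2Z)-3,7-dimethylocta-2,6-dien-1-ol
Product: 2 neryl TBS ether, tert-butyl{[(2Z)-3,7-dimethylocta-2,6-dien-1-yl]oxy}dimethylsilane
Conditions: TBSCl, imidazole, CH2Cl2, 0 °C to rt
Reagents that add atoms: tert-butyldimethylsilyl chloride, CC(C)(C)[Si](C)(C)Cl
Why: Imidazole-promoted silylation of a primary alcohol; the TBS ether withstands the oxidation, bromination, carbanion and hydride steps that follow and, as an allylic ether, lowers the reactivity of the neighbouring Z alkene towards the oxidant of step 2.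

Step 2
Reactants: 2 neryl TBS ether
Product: 3 (2E,6Z)-8-[(tert-butyldimethylsilyl)oxy]-2,6-dimethylocta-2,6-dien-1-ol
Conditions: SeO2 (0.3 equiv), t-BuOOH (3 equiv), salicylic acid (0.1 equiv), CH2Cl2, 0 °C to rt
Reagents that add atoms: selenium dioxide, O=[Se]=O (hands over the oxygen); tert-butyl hydroperoxide, CC(C)(C)OO (regenerates SeO2 and is the net oxygen source)
Why: SeO2-catalysed allylic hydroxylation (ene reaction, then [2,3]-sigmatropic shift) takes the remote, more electron-rich isopropylidene alkene and, as is general for such termini, its (E)-methyl group, so the new allylic alcohol is E; the Z alkene next to the silyloxy group is deactivated and stays. Conversion is held below completion, and any enal from over-oxidation can be returned to 3 with NaBH4.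

Step 3
Reactants: 3 (2E,6Z)-8-[(tert-butyldimethylsilyl)oxy]-2,6-dimethylocta-2,6-dien-1-ol
Product: 4 {[(2Z,6E)-8-bromo-3,7-dimethylocta-2,6-dien-1-yl]oxy}(tert-butyl)dimethylsilane
Conditions: CBr4, PPh3, CH2Cl2, −20 to 0 °C
Reagents that add atoms: carbon tetrabromide, BrC(Br)(Br)Br
Why: Appel bromination of a primary allylic alcohol proceeds by SN2 displacement of the oxyphosphonium group at low temperature, without allylic transposition and without harm to the silyl ether; 4 is used promptly.

Step 4
Reactants: 5 (2E,6E)-farnesol, (2E,6E)-3,7,11-trimethyldodeca-2,6,10-trien-1-ol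
Product: 6 (2E,6E)-farnesyl bromide, (2E,6E)-1-bromo-3,7,11-trimethyldodeca-2,6,10-triene
Conditions: PBr3 (0.4 equiv), Et2O, −10 to 0 °C
Reagents that add atoms: phosphorus tribromide, BrP(Br)Br
Why: Standard conversion of a primary allylic alcohol into its bromide; substitution at the primary carbon at low temperature keeps the 2E geometry.

Step 5
Reactants: 6 (2E,6E)-farnesyl bromide
Product: 7 (2E,6E)-farnesyl phenyl sulfone, {[(2E,6E)-3,7,11-trimethyldodeca-2,6,10-trien-1-yl]sulfonyl}benzene
Conditions: PhSO2Na, DMF, 0 °C to rt
Reagents that add atoms: sodium benzenesulfinate, [Na+].[O-]S(=O)c1ccccc1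
Why: S-alkylation of the ambident sulfinate by a soft primary allylic bromide in a dipolar aprotic solvent (SN2, no transposition) gives the allylic sulfone.

Step 6
Reactants: 7 (2E,6E)-farnesyl phenyl sulfone; 4 {[(2Z,6E)-8-bromo-3,7-dimethylocta-2,6-dien-1-yl]oxy}(tert-butyl)dimethylsilane
Product: 9 tert-butyl(dimethyl){[(2Z,6E,10E,14E)-3,7,11,15,19-pentamethyl-9-(phenylsulfonyl)icosa-2,6,10,14,18-pentaen-1-yl]oxy}silane (both epimers at the sulfonyl-bearing carbon), via lithiated sulfone 8 (not isolated)
Conditions: n-BuLi (1.05 equiv), THF, −78 °C; then 4, −78 to −30 °C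
Reagents that add atoms: none
Why: Biellmann-type coupling: the α-sulfonyl allyl carbanion 8 is alkylated at its α-carbon by the primary allylic bromide in an SN2 reaction, which joins C9 to C10 (target numbering) head to tail; no alkene takes part, so the 2Z,6E geometry of 4 and the E,E geometry of 7 are carried over.

Step 7
Reactants: 9 C25 sulfone
Product: 10 tert-butyl(dimethyl){[(2Z,6E,10E,14E)-3,7,11,15,19-pentamethylicosa-2,6,10,14,18-pentaen-1-yl]oxy}silane
Conditions: Pd(dppp)Cl2 (5 mol%; dppp = 1,3-bis(diphenylphosphino)propane), LiBHEt3 (2.5 equiv), THF, 0 °C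
Reagents that add atoms: none
Why: Palladium-catalysed hydride desulfonylation of an allylic sulfone: zerovalent palladium formed in situ ionises the C–S bond to a π-allyl complex and hydride goes to the less substituted terminus, the carbon that carried the sulfonyl group, so the adjacent trisubstituted alkene keeps its position and E geometry. The silyl ether and the isolated alkenes do not react.

Step 8
Reactants: 10 C25 silyl ether
Product: 11 (2Z,6E,10E,14E)-geranylfarnesol, (2Z,6E,10E,14E)-3,7,11,15,19-pentamethylicosa-2,6,10,14,18-pentaen-1-ol
Conditions: TBAF, THF, 0 °C to rt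
Reagents that add atoms: none
Why: Fluoride cleavage of the silyl ether; no other group responds.

Step 9
Reactants: 11 (2Z,6E,10E,14E)-geranylfarnesol
Product: 12 (2Z,6E,10E,14E)-1-chloro-3,7,11,15,19-pentamethylicosa-2,6,10,14,18-pentaene
Conditions: NCS, Me2S, CH2Cl2, −40 to 0 °C
Reagents that add atoms: N-chlorosuccinimide, O=C1CCC(=O)N1Cl
Why: Corey–Kim chlorination: the alkoxysulfonium salt is displaced by chloride at the primary carbon under neutral conditions at low temperature, which avoids ionisation of the Z-allylic system (no Z to E change, no tertiary chloride); 12 is used at once.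

Step 10
Reactants: 12 (2Z)-geranylfarnesyl chloride
Product: 13 (2Z,6E,10E,14E)-geranylfarnesyl diphosphate, (2Z,6E,10E,14E)-3,7,11,15,19-pentamethylicosa-2,6,10,14,18-pentaen-1-yl trihydrogen diphosphate (isolated as the ammonium salt)
Conditions: (n-Bu4N)3HP2O7 (2 equiv), MeCN, rt; then Dowex 50W-X8 (NH4+ form), aqueous NH4HCO3/i-PrOH; cellulose chromatography
Reagents that add atoms: tris(tetrabutylammonium) hydrogen diphosphate, CCCC[N+](CCCC)(CCCC)CCCC.CCCC[N+](CCCC)(CCCC)CCCC.CCCC[N+](CCCC)(CCCC)CCCC.OP(=O)([O-])OP(=O)([O-])[O-]
Why: Davisson–Poulter displacement: the non-basic, acetonitrile-soluble diphosphate salt substitutes the primary allylic chloride by SN2 with retention of the 2Z geometry; cation exchange gives the water-soluble ammonium salt that the enzyme needs.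

Step 11
Reactants: 13 (2Z,6E,10E,14E)-geranylfarnesyl diphosphate
Product: 14 (1S,3Z,7E,11E)-4,8,12-trimethyl-1-[(2R)-6-methylhept-5-en-2-yl]cyclotetradeca-3,7,11-trien-1-ol
Conditions: recombinant class 1 sesterterpene synthase (selected by screening, see Why), MgCl2 (10 mM), HEPES buffer pH 7.5, 10% glycerol, 30 °C, hexane overlay
Reagents that add atoms: water, O
Why: Proposed new method: no characterised synthase is known to deliver 14, so the step is argued from mechanism and from the closest known reaction type, the 1,14-macrocyclisation of geranylgeranyl and geranylfarnesyl diphosphates by class 1 terpene synthases with subsequent hydride shift and capture of water. The magnesium cluster held by the aspartate-rich motifs ionises the diphosphate of 13 and leaves the cisoid C2–C3–C4 allyl cation, whose Z geometry is already built into the substrate. The C1=C15 alkene, folded over C2 by the hydrophobic cavity, attacks with its less substituted carbon C1 and closes the 14-membered ring in the exo mode at a trigonal carbon (C15 stays outside the ring and becomes a tertiary cation). A suprafacial 1,2-hydride shift from C1 to C15 sets C15 (R) and moves the charge to the ring carbon C1; the face of C15 that takes the hydride is dictated by the C1–C15 rotamer that the fold enforces. An active-site water then adds to one face of the C1 cation and sets C1 (S), so both centres are under catalyst control and come from an achiral substrate. The step needs site selectivity for C2–C1 closure over the six-membered C2–C7 closure that cisoid allyl cations normally prefer and over C2–C11 and C2–C19 closure, and it needs hydration to win over proton loss. The substrate secures only part of this (the head-to-tail spacing that brings C1 within reach of C2, Markovnikov attack giving a tertiary cation, a near-thermoneutral tertiary-to-tertiary hydride shift); the rest must come from the enzyme, to be found by screening cyclases that accept geranylfarnesyl diphosphate (bacterial, plant and the cyclase domains of fungal bifunctional sesterterpene synthases) with 13 and then reshaping the residues that line the C6–C8 region.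

Step 12
Reactants: 14 deoxy macrocycle
Product: 15 (1S,3Z,7E,11E)-1-[(2R,5E)-7-hydroxy-6-methylhept-5-en-2-yl]-4,8,12-trimethylcyclotetradeca-3,7,11-trien-1-ol
Conditions: SeO2 (0.3 equiv), t-BuOOH (2 equiv), salicylic acid (0.1 equiv), CH2Cl2, 0 °C, to partial conversion
Reagents that add atoms: selenium dioxide, O=[Se]=O (hands over the oxygen); tert-butyl hydroperoxide, CC(C)(C)OO (regenerates SeO2 and is the net oxygen source)
Why: SeO2-catalysed allylic hydroxylation as in step 2: of the four trisubstituted alkenes only the side-chain isopropylidene has two methyl groups on its disubstituted carbon and an open approach, the pattern this oxidant prefers in polyprenyl chains, and the ene/[2,3] sequence gives the (E)-allylic alcohol; the tertiary alcohol and both stereocentres are not touched. The reaction is stopped early and 14 is recovered, to hold back oxidation at ring allylic positions.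

## Compound list

1 | nerol, (2Z)-3,7-dimethylocta-2,6-dien-1-ol | OC/C=C(/C)CCC=C(C)C | starting material
2 | tert-butyl{[(2Z)-3,7-dimethylocta-2,6-dien-1-yl]oxy}dimethylsilane | CC(C)(C)[Si](C)(C)OC/C=C(/C)CCC=C(C)C | intermediate
3 | (2E,6Z)-8-[(tert-butyldimethylsilyl)oxy]-2,6-dimethylocta-2,6-dien-1-ol | CC(C)(C)[Si](C)(C)OC/C=C(/C)CC/C=C(\C)CO | intermediate
4 | {[(2Z,6E)-8-bromo-3,7-dimethylocta-2,6-dien-1-yl]oxy}(tert-butyl)dimethylsilane | CC(C)(C)[Si](C)(C)OC/C=C(/C)CC/C=C(\C)CBr | intermediate
5 | (2E,6E)-farnesol, (2E,6E)-3,7,11-trimethyldodeca-2,6,10-trien-1-ol | OC/C=C(\C)CC/C=C(\C)CCC=C(C)C | starting material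
6 | (2E,6E)-farnesyl bromide, (2E,6E)-1-bromo-3,7,11-trimethyldodeca-2,6,10-triene | BrC/C=C(\C)CC/C=C(\C)CCC=C(C)C | intermediate
7 | (2E,6E)-farnesyl phenyl sulfone, {[(2E,6E)-3,7,11-trimethyldodeca-2,6,10-trien-1-yl]sulfonyl}benzene | O=S(=O)(C/C=C(\C)CC/C=C(\C)CCC=C(C)C)c1ccccc1 | intermediate
8 | lithiated sulfone, {[(2E,6E)-1-lithio-3,7,11-trimethyldodeca-2,6,10-trien-1-yl]sulfonyl}benzene | [Li]C(/C=C(\C)CC/C=C(\C)CCC=C(C)C)S(=O)(=O)c1ccccc1 | intermediate (not isolated)
9 | tert-butyl(dimethyl){[(2Z,6E,10E,14E)-3,7,11,15,19-pentamethyl-9-(phenylsulfonyl)icosa-2,6,10,14,18-pentaen-1-yl]oxy}silane, both epimers at the sulfonyl-bearing carbon | CC(C)(C)[Si](C)(C)OC/C=C(/C)CC/C=C(\C)CC(S(=O)(=O)c1ccccc1)/C=C(\C)CC/C=C(\C)CCC=C(C)C | intermediate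
10 | tert-butyl(dimethyl){[(2Z,6E,10E,14E)-3,7,11,15,19-pentamethylicosa-2,6,10,14,18-pentaen-1-yl]oxy}silane | CC(C)(C)[Si](C)(C)OC/C=C(/C)CC/C=C(\C)CC/C=C(\C)CC/C=C(\C)CCC=C(C)C | intermediate
11 | (2Z,6E,10E,14E)-geranylfarnesol, (2Z,6E,10E,14E)-3,7,11,15,19-pentamethylicosa-2,6,10,14,18-pentaen-1-ol | OC/C=C(/C)CC/C=C(\C)CC/C=C(\C)CC/C=C(\C)CCC=C(C)C | intermediate
12 | (2Z,6E,10E,14E)-1-chloro-3,7,11,15,19-pentamethylicosa-2,6,10,14,18-pentaene | ClC/C=C(/C)CC/C=C(\C)CC/C=C(\C)CC/C=C(\C)CCC=C(C)C | intermediate
13 | (2Z,6E,10E,14E)-geranylfarnesyl diphosphate (free acid drawn; ammonium salt used) | OP(=O)(O)OP(=O)(O)OC/C=C(/C)CC/C=C(\C)CC/C=C(\C)CC/C=C(\C)CCC=C(C)C | intermediate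
14 | (1S,3Z,7E,11E)-4,8,12-trimethyl-1-[(2R)-6-methylhept-5-en-2-yl]cyclotetradeca-3,7,11-trien-1-ol | C/C1=C/C[C@](O)([C@H](C)CCC=C(C)C)CC/C(C)=C/CC/C(C)=C/CC1 | intermediate
15 | (1S,3Z,7E,11E)-1-[(2R,5E)-7-hydroxy-6-methylhept-5-en-2-yl]-4,8,12-trimethylcyclotetradeca-3,7,11-trien-1-ol | C/C1=C/C[C@](O)([C@H](C)CC/C=C(\C)CO)CC/C(C)=C/CC/C(C)=C/CC1 | target

## Step count and least certain steps

Total: 12 steps. Longest linear sequence: 10 steps (steps 1, 2, 3, 6, 7, 8, 9, 10, 11, 12, from 1 to 15); the farnesol branch (steps 4 and 5) joins at step 6.

Step 11 (key step, proposed new method). Most likely failure: no screened or engineered enzyme channels 13 to 14. The cisoid allyl cation can close the six-membered ring with the C7=C8 alkene, the macrocyclic cation can lose a proton instead of shifting hydride, water can add at C15 before the shift, or the fold can produce the other enantiomeric series. The cause is that ring size, hydride shift and both faces depend on an active-site contour that has not been shown for this product.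

Fallback (known chemistry; sets out from 1, returns at 14): the ring is closed by an allylic sulfone carbanion on a 2,2-disubstituted epoxide, and the two stereocentres are set beforehand by catalyst control.
- Stereodiad fragment. Hydrogenation of 1 over Ru(OAc)2[(R)-BINAP] should give (R)-citronellol F1, which sets C15, and TEMPO/PhI(OAc)2 oxidation gives (R)-citronellal F2. α-Methylenation (aqueous CH2O, pyrrolidine, propionic acid) gives the α-methylene aldehyde F3, and NaBH4/CeCl3·7H2O gives allylic alcohol F4. Sharpless epoxidation (Ti(OiPr)4, L-(+)-diethyl tartrate, t-BuOOH) gives epoxy alcohol F5, which fixes C1, and TBSCl/imidazole gives silyl ether F6.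
- Ring-chain fragment. Geranyl bromide (BrC/C=C(\C)CCC=C(C)C) is alkylated with lithiated 1-(trimethylsilyl)propyne to silyl enyne F7. SeO2/t-BuOOH oxidation of the terminal (E)-methyl group gives allylic alcohol F8, NaH/4-methoxybenzyl chloride gives PMB ether F9, and K2CO3/MeOH gives terminal alkyne F10.
- Coupling and Z alkene. The lithium acetylide of F10 with BF3·OEt2 opens F6 at its CH2 group (the future C2) to give homopropargylic alcohol F11. Hydroxyl-directed syn-methylmagnesiation (MeMgBr, Fe(acac)3 cat.) puts the methyl group on C4 and gives the (3Z)-homoallylic alcohol F12.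
- Epoxide and sulfone. TBAF gives diol F13, N-tosylimidazole/NaH closes the C1–C14 epoxide F14, DDQ frees allylic alcohol F15, CBr4/PPh3 gives allylic bromide F16, and PhSO2Na gives epoxy sulfone F17.
- Ring closure. LiN(SiMe3)2 at high dilution should join C13 to C14 and give the macrocyclic hydroxy sulfone F18. Pd(dppp)Cl2/LiBHEt3 (or buffered sodium amalgam) removes the sulfonyl group to give 14; hydride can enter at C13 or C11 here, so Δ11 and Δ12 isomers may have to be separated.

Step 12. Most likely failure: loss of site selectivity, with ene oxidation at ring allylic positions competing with the side-chain terminus, and over-oxidation to the enal, because all four alkenes are trisubstituted and differ only in their surroundings. Fallback (sets out from 14, returns at 15): cross-metathesis of 14 with methacrolein (second-generation Hoveyda–Grubbs catalyst, CH2Cl2, 40 °C) exchanges the isopropylidene terminus, the least hindered trisubstituted alkene, for the (E)-enal F19, and NaBH4/CeCl3·7H2O reduces it to 15.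

Step 7. Most likely failure: hydride delivery to the wrong allyl terminus or syn–anti isomerisation of the π-allyl intermediate, which would shift the C11=C12 alkene or erode its E geometry. Fallback (sets out from 5, uses 4, returns at 10): 5 is converted with NCS/Me2S into farnesyl chloride F20, which with Rieke barium (BaI2, lithium biphenylide, THF, −78 °C) gives farnesylbarium chloride F21. This reagent couples with bromide 4 at its α-carbon with retention of the alkene geometries of both partners and gives 10 directly, so no sulfone has to be removed.

Step 10 (with step 9). Most likely failure: ionisation of the Z-allylic chloride or diphosphate, leading to Z to E isomerisation, allylic transposition to the tertiary isomer or hydrolysis, because the C2–C4 allyl system is a good cation precursor. Fallback (sets out from 11, returns at 13): phosphorylation of 11 with Cl3CCN and bis(triethylammonium) hydrogen phosphate in MeCN builds the monophosphate F22 and, on repeated addition, the diphosphate 13 by phosphoryl transfer to oxygen. The C–O bond of 11 is never broken, so the allyl system cannot rearrange, and 13 is separated from mono- and triphosphate by ion-exchange chromatography.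

## Further compounds

F1 | step 11 | (R)-citronellol, (3R)-3,7-dimethyloct-6-en-1-ol | OCC[C@H](C)CCC=C(C)C
F2 | step 11 | (R)-citronellal, (3R)-3,7-dimethyloct-6-enal | O=CC[C@H](C)CCC=C(C)C
F3 | step 11 | (3R)-3,7-dimethyl-2-methylideneoct-6-enal | O=CC(=C)[C@H](C)CCC=C(C)C
F4 | step 11 | (3R)-3,7-dimethyl-2-methylideneoct-6-en-1-ol | OCC(=C)[C@H](C)CCC=C(C)C
F5 | step 11 | {(2S)-2-[(2R)-6-methylhept-5-en-2-yl]oxiran-2-yl}methanol | OC[C@]1(CO1)[C@H](C)CCC=C(C)C
F6 | step 11 | tert-butyl(dimethyl)({(2R)-2-[(2R)-6-methylhept-5-en-2-yl]oxiran-2-yl}methoxy)silane | CC(C)(C)[Si](C)(C)OC[C@]1(CO1)[C@H](C)CCC=C(C)C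
F7 | step 11 | [(5E)-6,10-dimethylundeca-5,9-dien-1-yn-1-yl](trimethyl)silane | C[Si](C)(C)C#CCC/C=C(\C)CCC=C(C)C
F8 | step 11 | (2E,6E)-2,6-dimethyl-11-(trimethylsilyl)undeca-2,6-dien-10-yn-1-ol | C[Si](C)(C)C#CCC/C=C(\C)CC/C=C(\C)CO
F9 | step 11 | {(5E,9E)-11-[(4-methoxyphenyl)methoxy]-6,10-dimethylundeca-5,9-dien-1-yn-1-yl}(trimethyl)silane | COc1ccc(COC/C(C)=C/CC/C(C)=C/CCC#C[Si](C)(C)C)cc1
F10 | step 11 | 1-({[(2E,6E)-2,6-dimethylundeca-2,6-dien-10-yn-1-yl]oxy}methyl)-4-methoxybenzene | COc1ccc(COC/C(C)=C/CC/C(C)=C/CCC#C)cc1
F11 | step 11 | (2S,3R)-1-[(tert-butyldimethylsilyl)oxy]-2-{(6E,10E)-12-[(4-methoxyphenyl)methoxy]-7,11-dimethyldodeca-6,10-dien-2-yn-1-yl}-3,7-dimethyloct-6-en-2-ol | COc1ccc(COC/C(C)=C/CC/C(C)=C/CCC#CC[C@@](O)(CO[Si](C)(C)C(C)(C)C)[C@H](C)CCC=C(C)C)cc1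
F12 | step 11 | (2S,3R)-1-[(tert-butyldimethylsilyl)oxy]-2-{(2Z,6E,10E)-12-[(4-methoxyphenyl)methoxy]-3,7,11-trimethyldodeca-2,6,10-trien-1-yl}-3,7-dimethyloct-6-en-2-ol | COc1ccc(COC/C(C)=C/CC/C(C)=C/CC/C(C)=C\C[C@@](O)(CO[Si](C)(C)C(C)(C)C)[C@H](C)CCC=C(C)C)cc1
F13 | step 11 | (2S,3R)-2-{(2Z,6E,10E)-12-[(4-methoxyphenyl)methoxy]-3,7,11-trimethyldodeca-2,6,10-trien-1-yl}-3,7-dimethyloct-6-ene-1,2-diol | COc1ccc(COC/C(C)=C/CC/C(C)=C/CC/C(C)=C\C[C@@](O)(CO)[C@H](C)CCC=C(C)C)cc1
F14 | step 11 | (2S)-2-{(2Z,6E,10E)-12-[(4-methoxyphenyl)methoxy]-3,7,11-trimethyldodeca-2,6,10-trien-1-yl}-2-[(2R)-6-methylhept-5-en-2-yl]oxirane | COc1ccc(COC/C(C)=C/CC/C(C)=C/CC/C(C)=C\C[C@@]2(CO2)[C@H](C)CCC=C(C)C)cc1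
F15 | step 11 | (2E,6E,10Z)-2,6,10-trimethyl-12-{(2S)-2-[(2R)-6-methylhept-5-en-2-yl]oxiran-2-yl}dodeca-2,6,10-trien-1-ol | OC/C(C)=C/CC/C(C)=C/CC/C(C)=C\C[C@@]1(CO1)[C@H](C)CCC=C(C)C
F16 | step 11 | (2S)-2-[(2Z,6E,10E)-12-bromo-3,7,11-trimethyldodeca-2,6,10-trien-1-yl]-2-[(2R)-6-methylhept-5-en-2-yl]oxirane | BrC/C(C)=C/CC/C(C)=C/CC/C(C)=C\C[C@@]1(CO1)[C@H](C)CCC=C(C)C
F17 | step 11 | (2S)-2-[(2R)-6-methylhept-5-en-2-yl]-2-[(2Z,6E,10E)-3,7,11-trimethyl-12-(phenylsulfonyl)dodeca-2,6,10-trien-1-yl]oxirane | O=S(=O)(c1ccccc1)C/C(C)=C/CC/C(C)=C/CC/C(C)=C\C[C@@]2(CO2)[C@H](C)CCC=C(C)C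
F18 | step 11 | (1R,3Z,7E,11E)-4,8,12-trimethyl-1-[(2R)-6-methylhept-5-en-2-yl]-13-(phenylsulfonyl)cyclotetradeca-3,7,11-trien-1-ol, either configuration at C13 | C/C1=C/C[C@](O)([C@H](C)CCC=C(C)C)CC(S(=O)(=O)c2ccccc2)/C(C)=C/CC/C(C)=C/CC1
F19 | step 12 | (2E,6R)-6-[(1S,3Z,7E,11E)-1-hydroxy-4,8,12-trimethylcyclotetradeca-3,7,11-trien-1-yl]-2-methylhept-2-enal | C/C1=C/C[C@](O)([C@H](C)CC/C=C(\C)C=O)CC/C(C)=C/CC/C(C)=C/CC1
F20 | step 7 | (2E,6E)-farnesyl chloride, (2E,6E)-1-chloro-3,7,11-trimethyldodeca-2,6,10-triene | ClC/C=C(\C)CC/C=C(\C)CCC=C(C)C
F21 | step 7 | (2E,6E)-farnesylbarium chloride | Cl[Ba]C/C=C(\C)CC/C=C(\C)CCC=C(C)C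
F22 | step 10 | (2Z,6E,10E,14E)-geranylfarnesyl dihydrogen phosphate | OP(=O)(O)OC/C=C(/C)CC/C=C(\C)CC/C=C(\C)CC/C=C(\C)CCC=C(C)C
A1 | alternative 1 | cyclopentanone with C1 as quaternary α-carbon and C15 as methyl-bearing β-carbon | CC(C)(C)[Si](C)(C)OCCCC#CC[C@@]1(C(=O)CC[C@H]1C)CCC#C[Si](C)(C)C
A2 | alternative 1 | six-membered lactone from Baeyer–Villiger oxidation of A1 | CC(C)(C)[Si](C)(C)OCCCC#CC[C@@]1(OC(=O)CC[C@H]1C)CCC#C[Si](C)(C)C
A3 | alternative 2 | methyl-capped diyne, triethylsilyl ether at C1 and TBS ether on the side chain | CC#CC[C@](O[Si](CC)(CC)CC)([C@H](C)CC/C=C(\C)CO[Si](C)(C)C(C)(C)C)CC/C(C)=C/CC/C(C)=C/CCC#CC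
A4 | alternative 2 | 14-membered cycloalkyne from ring-closing alkyne metathesis of A3 | C1#CC[C@](O[Si](CC)(CC)CC)([C@H](C)CC/C=C(\C)CO[Si](C)(C)C(C)(C)C)CC/C(C)=C/CC/C(C)=C/CC1
A5 | alternative 3 | open-chain epoxy sulfone (C1–C14 epoxide, phenylsulfonyl on C13, TBS ether on the side chain) | O=S(=O)(c1ccccc1)C/C(C)=C/CC/C(C)=C/CC/C(C)=C\C[C@@]2(CO2)[C@H](C)CC/C=C(\C)CO[Si](C)(C)C(C)(C)C
A6 | alternative 3 | macrocyclic hydroxy sulfone, either configuration at C13 | C/C1=C/C[C@](O)([C@H](C)CC/C=C(\C)CO[Si](C)(C)C(C)(C)C)CC(S(=O)(=O)c2ccccc2)/C(C)=C/CC/C(C)=C/CC1
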